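The route rests on opening ring C of the isoflavone at O1–C8a and C4–C4a. The key step exploits the fact that O1 (on C8a) and the C4 carbonyl (on C4a) sit on adjacent carbons of ring A, so an aryne spanning C4a–C8a can take both from a single partner. The pre-formed enolate of a ring B 3-hydroxyacrylate adds through oxygen, and the aryl anion so created closes onto the cis ester, giving two bonds and the pyranone in one operation. The precursors are an ortho-silylaryl triflate that releases 3-bromo-5-(methoxymethoxy)benzyne, whose bromine (future C5) steers regiochemistry and is later removed, and the methyl 3-hydroxy-2-arylacrylate carrying the complete prenylated ring B.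

Key step: step 11

Remark: 5-bromo-2,4-dihydroxybenzaldehyde and 4-(methoxymethoxy)phenol are taken as purchasable; the hydroxyacrylate precursor is written as its hydrogen-bonded Z enol, which equilibrates with the E enol and the aldehyde tautomer, all giving the same enolate on deprotonation.

Step 1
Reactants: 1 5-bromo-2,4-dihydroxybenzaldehyde
Product: 2 5-bromo-2,4-bis(methoxymethoxy)benzaldehyde
Conditions: MOMCl (3 equiv), K2CO3, acetone, 0 °C to reflux
Reagents that add atoms: chloromethyl methyl ether, COCCl
Why: Williamson-type O-alkylation of both phenoxides by the reactive α-chloro ether; excess reagent and heat should overcome the hydrogen bond between the 2-OH and the aldehyde.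

Step 2
Reactants: 2 5-bromo-2,4-bis(methoxymethoxy)benzaldehyde
Product: 4 5-bromo-2,4-bis(methoxymethoxy)phenol, via aryl formate 3 (not isolated)
Conditions: mCPBA, CH2Cl2, 0 °C to rt; aq. NaHCO3 wash; then K2CO3 (cat.), MeOH, rt
Reagents that add atoms: 3-chloroperoxybenzoic acid, OOC(=O)c1cccc(Cl)c1
Why: Baeyer–Villiger (Dakin-type) oxidation in which the electron-rich 2,4-dialkoxyaryl group should migrate in preference to hydride, followed by base-catalysed methanolysis of the formate.

Step 3
Reactants: 4 5-bromo-2,4-bis(methoxymethoxy)phenol; 5 3-chloro-3-methylbut-1-yne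
Product: 6 1-bromo-2,4-bis(methoxymethoxy)-5-[(2-methylbut-3-yn-2-yl)oxy]benzene
Conditions: K2CO3, KI (cat.), CuI (cat.), acetone, 55 °C
Reagents that add atoms: none
Why: CuI-assisted O-propargylation of a phenoxide with a tertiary propargylic chloride, the standard entry to aryl 1,1-dimethylpropargyl ethers.

Step 4
Reactants: 6 1-bromo-2,4-bis(methoxymethoxy)-5-[(2-methylbut-3-yn-2-yl)oxy]benzene
Product: 7 1-bromo-2,4-bis(methoxymethoxy)-5-[(2-methylbut-3-en-2-yl)oxy]benzene
Conditions: H2 (1 atm), Pd/CaCO3 poisoned with Pb(OAc)2 (Lindlar catalyst), quinoline, EtOAc, rt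
Reagents that add atoms: none
Why: Lindlar semi-hydrogenation of the terminal alkyne should stop at the alkene on the poisoned catalyst, which is also expected to spare the aryl bromide.

Step 5
Reactants: 7 1-bromo-2,4-bis(methoxymethoxy)-5-[(2-methylbut-3-en-2-yl)oxy]benzene
Product: 8 3-bromo-4,6-bis(methoxymethoxy)-2-(3-methylbut-2-en-1-yl)phenol
Conditions: N,N-diethylaniline, 130 °C
Reagents that add atoms: none
Why: aromatic Claisen rearrangement ([3,3]-sigmatropic shift, then tautomerisation) to the only free ortho carbon, which turns the 1,1-dimethylallyl ether into the C-prenyl group.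

Step 6
Reactants: 8 3-bromo-4,6-bis(methoxymethoxy)-2-(3-methylbut-2-en-1-yl)phenol
Product: 9 3-bromo-1-methoxy-4,6-bis(methoxymethoxy)-2-(3-methylbut-2-en-1-yl)benzene
Conditions: MeI, K2CO3, DMF, rt
Reagents that add atoms: iodomethane, CI
Why: Williamson O-methylation of the phenoxide, which fixes the C5' methoxy group of ring B.

Step 7
Reactants: 9 3-bromo-1-methoxy-4,6-bis(methoxymethoxy)-2-(3-methylbut-2-en-1-yl)benzene
Product: 10 methyl 2-[5-methoxy-2,4-bis(methoxymethoxy)-6-(3-methylbut-2-en-1-yl)phenyl]acetate
Conditions: BrZnCH2CO2Me (from BrCH2CO2Me, Zn, TMSCl cat., THF), Pd(dba)2 (cat.), P(t-Bu)3 (cat.), THF, 60 °C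
Reagents that add atoms: methyl bromoacetate (used as its zinc enolate), COC(=O)CBr
Why: palladium-catalysed α-arylation of a zinc ester enolate (Reformatsky reagent) with an aryl bromide, in which the bulky electron-rich phosphine should allow oxidative addition at the hindered C–Br bond and the neutral zinc enolate should tolerate the acetals and the alkene.

Step 8
Reactants: 10 methyl 2-[5-methoxy-2,4-bis(methoxymethoxy)-6-(3-methylbut-2-en-1-yl)phenyl]acetate
Product: 12 methyl (Z)-3-hydroxy-2-[5-methoxy-2,4-bis(methoxymethoxy)-6-(3-methylbut-2-en-1-yl)phenyl]prop-2-enoate, via potassium enolate 11 (not isolated)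
Conditions: KOt-Bu (2 equiv), HCO2Me (excess), THF, 0 °C to rt; then cold dilute aq. HCl to pH 5
Reagents that add atoms: methyl formate, COC=O
Why: crossed Claisen condensation (C-formylation) of the potassium ester enolate with a non-enolisable formate, driven by formation of the stabilised enolate 11, which on mild acidification should give the hydrogen-bonded Z enol.

Step 9
Reactants: 13 4-(methoxymethoxy)phenol
Product: 14 2,6-dibromo-4-(methoxymethoxy)phenol
Conditions: NBS (2.05 equiv), i-Pr2NH (cat.), CH2Cl2, 0 °C
Reagents that add atoms: N-bromosuccinimide, O=C1CCC(=O)N1Br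
Why: amine-catalysed electrophilic ortho-bromination of a phenol, in which the free hydroxyl directs both bromines to its two ortho carbons and the non-acidic medium should spare the methoxymethyl ether.

Step 10
Reactants: 14 2,6-dibromo-4-(methoxymethoxy)phenol
Product: 18 2-bromo-4-(methoxymethoxy)-6-(trimethylsilyl)phenyl trifluoromethanesulfonate, via silyl ether 15 (not isolated), via aryllithium 16 (not isolated), via lithium phenoxide 17 (not isolated)
Conditions: HMDS, THF, 70 °C, then evaporation; n-BuLi (1.05 equiv), THF, −100 to −78 °C; Tf2O, −100 °C to rt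
Reagents that add atoms: hexamethyldisilazane, C[Si](C)(C)N[Si](C)(C)C; trifluoromethanesulfonic anhydride, O=S(=O)(OS(=O)(=O)C(F)(F)F)C(F)(F)F
Why: O-silylation, bromine–lithium exchange at one of the two equivalent bromines, anionic 1,3 O-to-C silyl shift (retro-Brook rearrangement) and O-triflation of the phenoxide, the standard one-flask conversion of an ortho-bromophenol into an ortho-silylaryl triflate.

Step 11
Reactants: 12 methyl (Z)-3-hydroxy-2-[5-methoxy-2,4-bis(methoxymethoxy)-6-(3-methylbut-2-en-1-yl)phenyl]prop-2-enoate; 18 2-bromo-4-(methoxymethoxy)-6-(trimethylsilyl)phenyl trifluoromethanesulfonate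
Product: 21 5-bromo-7-(methoxymethoxy)-3-[5-methoxy-2,4-bis(methoxymethoxy)-6-(3-methylbut-2-en-1-yl)phenyl]-4H-chromen-4-one, via sodium enolate 19 (not isolated), via aryne 20 (not isolated)
Conditions: NaH (1.0 equiv), THF, 0 °C; then 18 (1.5 equiv), CsF (4 equiv), THF, 65 °C
Reagents that add atoms: none
Why: Proposed new method: fluoride removes the silyl group of 18 and triflate departs to give aryne 20; the oxygen of sodium enolate 19 adds to the aryne carbon remote from bromine (future C8a), and the aryl anion thus placed at C4a, beside the C–Br bond, attacks the cis ester carbonyl and expels methoxide, so that O1–C8a and C4–C4a form in one flask. The closest known reactions are the fluoride-induced coupling of arynes with methyl salicylates, which gives xanthones by the same O-arylation and acyl capture, and the insertion of arynes into β-dicarbonyl compounds; an open-chain 3-hydroxyacrylate as the oxygen and acyl donor is the untested element. Ring C closes by 6-exo-trig addition of the aryl anion to the ester C=O followed by collapse of the tetrahedral intermediate, and no stereocentre is formed. Regiochemistry rests on the bromine at the 3-position of the aryne, whose inductive pull distorts the triple bond so that the nucleophile attacks the distal terminus and charge develops next to C–Br, which should outweigh the weak opposing bias of the alkoxy group destined for C7. O-arylation instead of C-arylation is secured by the fully substituted enolate carbon, shielded by the 2,6-disubstituted ring B. Ring closure needs the ester cis to the enolate oxygen, so the enolate is pre-formed with NaH and kept as a chelated, U-shaped (Z) sodium contact ion pair in THF, without crown ether or dipolar cosolvent that would favour the extended form, and without any proton source that could quench the aryl anion before it acylates.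

Step 12
Reactants: 21 5-bromo-7-(methoxymethoxy)-3-[5-methoxy-2,4-bis(methoxymethoxy)-6-(3-methylbut-2-en-1-yl)phenyl]-4H-chromen-4-one
Product: 22 7-(methoxymethoxy)-3-[5-methoxy-2,4-bis(methoxymethoxy)-6-(3-methylbut-2-en-1-yl)phenyl]-4H-chromen-4-one
Conditions: Pd(PPh3)4 (cat.), HCO2Na, DMF, 90 °C
Reagents that add atoms: none
Why: palladium-catalysed hydrodehalogenation with formate as hydride donor, in which the C–Br bond peri to the carbonyl is activated for oxidative addition while the trisubstituted prenyl alkene and the chromone should remain untouched.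

Step 13
Reactants: 22 7-(methoxymethoxy)-3-[5-methoxy-2,4-bis(methoxymethoxy)-6-(3-methylbut-2-en-1-yl)phenyl]-4H-chromen-4-one
Product: 23 kwakhurin, 7-hydroxy-3-[2,4-dihydroxy-5-methoxy-6-(3-methylbut-2-en-1-yl)phenyl]-4H-chromen-4-one
Conditions: HCl (2 M) in MeOH, 40 °C
Reagents that add atoms: none
Why: acid-catalysed acetal exchange should remove the three methoxymethyl ethers as dimethoxymethane, and the prenyl group, flanked by C5'-OMe and C1' and so lacking an ortho hydroxyl to cyclise onto, is expected to survive the mild acid.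

Compound list
1 | 5-bromo-2,4-dihydroxybenzaldehyde | O=Cc1cc(Br)c(O)cc1O | starting material
2 | 5-bromo-2,4-bis(methoxymethoxy)benzaldehyde | O=Cc1cc(Br)c(OCOC)cc1OCOC | intermediate
3 | 5-bromo-2,4-bis(methoxymethoxy)phenyl formate | O=COc1cc(Br)c(OCOC)cc1OCOC | intermediate (not isolated)
4 | 5-bromo-2,4-bis(methoxymethoxy)phenol | Oc1cc(Br)c(OCOC)cc1OCOC | intermediate
5 | 3-chloro-3-methylbut-1-yne | C#CC(C)(C)Cl | starting material
6 | 1-bromo-2,4-bis(methoxymethoxy)-5-[(2-methylbut-3-yn-2-yl)oxy]benzene | C#CC(C)(C)Oc1cc(Br)c(OCOC)cc1OCOC | intermediate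
7 | 1-bromo-2,4-bis(methoxymethoxy)-5-[(2-methylbut-3-en-2-yl)oxy]benzene | C=CC(C)(C)Oc1cc(Br)c(OCOC)cc1OCOC | intermediate
8 | 3-bromo-4,6-bis(methoxymethoxy)-2-(3-methylbut-2-en-1-yl)phenol | Oc1c(CC=C(C)C)c(Br)c(OCOC)cc1OCOC | intermediate
9 | 3-bromo-1-methoxy-4,6-bis(methoxymethoxy)-2-(3-methylbut-2-en-1-yl)benzene | COc1c(CC=C(C)C)c(Br)c(OCOC)cc1OCOC | intermediate
10 | methyl 2-[5-methoxy-2,4-bis(methoxymethoxy)-6-(3-methylbut-2-en-1-yl)phenyl]acetate | COC(=O)Cc1c(OCOC)cc(OCOC)c(OC)c1CC=C(C)C | intermediate
11 | potassium (Z)-3-methoxy-2-[5-methoxy-2,4-bis(methoxymethoxy)-6-(3-methylbut-2-en-1-yl)phenyl]-3-oxoprop-1-en-1-olate | COC(=O)/C(=C\[O-])c1c(OCOC)cc(OCOC)c(OC)c1CC=C(C)C.[K+] | intermediate (not isolated)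
12 | methyl (Z)-3-hydroxy-2-[5-methoxy-2,4-bis(methoxymethoxy)-6-(3-methylbut-2-en-1-yl)phenyl]prop-2-enoate | COC(=O)/C(=C\O)c1c(OCOC)cc(OCOC)c(OC)c1CC=C(C)C | intermediate
13 | 4-(methoxymethoxy)phenol | COCOc1ccc(O)cc1 | starting material
14 | 2,6-dibromo-4-(methoxymethoxy)phenol | COCOc1cc(Br)c(O)c(Br)c1 | intermediate
15 | [2,6-dibromo-4-(methoxymethoxy)phenoxy]trimethylsilane | COCOc1cc(Br)c(O[Si](C)(C)C)c(Br)c1 | intermediate (not isolated)
16 | [3-bromo-5-(methoxymethoxy)-2-(trimethylsilyloxy)phenyl]lithium | COCOc1cc(Br)c(O[Si](C)(C)C)c([Li])c1 | intermediate (not isolated)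
17 | lithium 2-bromo-4-(methoxymethoxy)-6-(trimethylsilyl)phenolate | COCOc1cc(Br)c([O-])c([Si](C)(C)C)c1.[Li+] | intermediate (not isolated)
18 | 2-bromo-4-(methoxymethoxy)-6-(trimethylsilyl)phenyl trifluoromethanesulfonate | COCOc1cc(Br)c(OS(=O)(=O)C(F)(F)F)c([Si](C)(C)C)c1 | intermediate
19 | sodium (Z)-3-methoxy-2-[5-methoxy-2,4-bis(methoxymethoxy)-6-(3-methylbut-2-en-1-yl)phenyl]-3-oxoprop-1-en-1-olate | COC(=O)/C(=C\[O-])c1c(OCOC)cc(OCOC)c(OC)c1CC=C(C)C.[Na+] | intermediate (not isolated)
20 | 3-bromo-5-(methoxymethoxy)benzyne | COCOC1=CC#CC(Br)=C1 | intermediate (not isolated)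
21 | 5-bromo-7-(methoxymethoxy)-3-[5-methoxy-2,4-bis(methoxymethoxy)-6-(3-methylbut-2-en-1-yl)phenyl]-4H-chromen-4-one | COc1c(OCOC)cc(OCOC)c(-c2coc3cc(OCOC)cc(Br)c3c2=O)c1CC=C(C)C | intermediate
22 | 7-(methoxymethoxy)-3-[5-methoxy-2,4-bis(methoxymethoxy)-6-(3-methylbut-2-en-1-yl)phenyl]-4H-chromen-4-one | COc1c(OCOC)cc(OCOC)c(-c2coc3cc(OCOC)ccc3c2=O)c1CC=C(C)C | intermediate
23 | kwakhurin, 7-hydroxy-3-[2,4-dihydroxy-5-methoxy-6-(3-methylbut-2-en-1-yl)phenyl]-4H-chromen-4-one | COc1c(O)cc(O)c(-c2coc3cc(O)ccc3c2=O)c1CC=C(C)C | target

Total step count: 13.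
Longest linear sequence: 11 steps (steps 1 to 8, then 11, 12 and 13); steps 9 and 10 form the two-step branch to the aryne precursor.

Steps most likely to fail

Step 11 (the proposed new method). Three processes could divert it: loss of bromide from the ortho-bromoaryl anion, giving a second aryne before acyl transfer; O-arylation through the extended enolate conformer, which sets the ester trans to the new aryl ether and leaves an uncyclised enol ether after protonation; and attack at the aryne terminus next to bromine. The fallback is the established isoflavone assembly by Suzuki–Miyaura coupling; it sets out from 9 and comes back at 22. Bromine–lithium exchange on 9 (n-BuLi, THF, −78 °C) and quench with 2-isopropoxy-4,4,5,5-tetramethyl-1,3,2-dioxaborolane should give the aryl pinacol boronate, 2-[5-methoxy-2,4-bis(methoxymethoxy)-6-(3-methylbut-2-en-1-yl)phenyl]-4,4,5,5-tetramethyl-1,3,2-dioxaborolane F1. Ring A would come from purchased 1-(2,4-dihydroxyphenyl)ethanone F2, in which MOMCl and K2CO3 in acetone at rt should protect only the non-chelated 4-OH to give 1-[2-hydroxy-4-(methoxymethoxy)phenyl]ethanone F3. Condensation of F3 with DMF dimethyl acetal should give the enaminone (E)-3-(dimethylamino)-1-[2-hydroxy-4-(methoxymethoxy)phenyl]prop-2-en-1-one F4, and iodine with pyridine in CHCl3 should cyclise it to 3-iodo-7-(methoxymethoxy)-4H-chromen-4-one F5. Coupling of F1 with F5 (Pd(OAc)2, SPhos, K3PO4, toluene/water, 80 °C) should give 22 directly, so steps 7, 8, 11 and 12 are bypassed.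

Step 7. Oxidative addition and transmetalation at the doubly ortho-substituted, electron-rich C–Br bond may be slow, so that protodebromination or recovery of the bromide competes with coupling. The fallback avoids palladium; it sets out from 9 and comes back at 10. Bromine–lithium exchange (n-BuLi, THF, −78 °C) and opening of ethylene oxide by the aryllithium should give 2-[5-methoxy-2,4-bis(methoxymethoxy)-6-(3-methylbut-2-en-1-yl)phenyl]ethan-1-ol F6. Oxidation with TEMPO (cat.) and PhI(OAc)2 in MeCN/water should give 2-[5-methoxy-2,4-bis(methoxymethoxy)-6-(3-methylbut-2-en-1-yl)phenyl]acetic acid F7 without touching the alkene, and esterification with MeI and K2CO3 in DMF should give 10.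

Step 4. The terminal alkene may be reduced further to the saturated tert-pentyl ether, which cannot rearrange, or the C–Br bond may undergo hydrogenolysis on palladium. The fallback avoids hydrogenation; it sets out from 4 and comes back at 7. Tsuji–Trost O-allylation of phenol 4 with tert-butyl 2-methylbut-3-en-2-yl carbonate (Pd(PPh3)4 cat., THF, 0 °C) should give the branched ether 7 directly, since phenoxide attack at the more substituted allyl terminus is kinetically preferred and the cold zerovalent palladium catalyst is not expected to insert into the electron-rich aryl bromide. This fallback makes no compound outside the list (F0).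

Further compounds
F1 | step 11 | 2-[5-methoxy-2,4-bis(methoxymethoxy)-6-(3-methylbut-2-en-1-yl)phenyl]-4,4,5,5-tetramethyl-1,3,2-dioxaborolane | COc1c(CC=C(C)C)c(B2OC(C)(C)C(C)(C)O2)c(OCOC)cc1OCOC
F2 | step 11 | 1-(2,4-dihydroxyphenyl)ethanone (purchased) | CC(=O)c1ccc(O)cc1O
F3 | step 11 | 1-[2-hydroxy-4-(methoxymethoxy)phenyl]ethanone | CC(=O)c1ccc(OCOC)cc1O
F4 | step 11 | (E)-3-(dimethylamino)-1-[2-hydroxy-4-(methoxymethoxy)phenyl]prop-2-en-1-one | CN(C)/C=C/C(=O)c1ccc(OCOC)cc1O
F5 | step 11 | 3-iodo-7-(methoxymethoxy)-4H-chromen-4-one | O=c1c(I)coc2cc(OCOC)ccc12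
F6 | step 7 | 2-[5-methoxy-2,4-bis(methoxymethoxy)-6-(3-methylbut-2-en-1-yl)phenyl]ethan-1-ol | OCCc1c(OCOC)cc(OCOC)c(OC)c1CC=C(C)C
F7 | step 7 | 2-[5-methoxy-2,4-bis(methoxymethoxy)-6-(3-methylbut-2-en-1-yl)phenyl]acetic acid | OC(=O)Cc1c(OCOC)cc(OCOC)c(OC)c1CC=C(C)C
F0 | step 4 | none | none
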